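Assumption: (2E)-3-methylpent-2-enoic acid, (2S)-2-methylbutanoic acid, 3-bromo-2-methoxyprop-1-ene and 1,1-diacetoxyethane are bought as such; in the explanations C1–C7a are the indane locants of the target (C1 side-chain carbon, C2 ketone, C4 methylidene, C5 enoate, C6 methylbutanoate, C7 isopropyl).

**Retrosynthetic overview**
1. C1 side chain last: the ring B enol ether (C1=C2) adds to a 1-acetoxyethyl cation, which also unmasks the C2 ketone.
2. C6 ester by acylation; C5–O bond by a stereoretentive palladium/boron-catalysed 1,2-opening of a 4-methylidene-5,6-epoxide with the free enoic acid (key C–O bond).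
3. Ring B (five-membered) by ring-closing metathesis of a trans vinyl/2-methoxyallyl pair; C4 methylidene by Wittig reaction.
4. The trans pair by conjugate vinylation and enolate allylation of a 5,6-epoxycyclohex-2-enone.
5. Ring A (six-membered) is made first: (R)-cryptone from 3-methylbutanal and butenone, then epoxidation and dehydrogenation; ring B second.

**Route**

Step 1
Reactants: 1 3-methylbutanal; 2 but-3-en-2-one
Product: 4 (4R)-4-(propan-2-yl)cyclohex-2-en-1-one, via keto aldehyde 3 (not isolated)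
Conditions: (R)-α,α-diphenylprolinol methyl ether (5 mol%), ethyl 3,4-dihydroxybenzoate (20 mol%), neat, 4 °C; then LiOH, iPrOH, rt
Reagents that add atoms: none
Why: Enamine-catalysed asymmetric Michael addition followed by base-induced intramolecular aldol condensation (Robinson-type annulation); the diphenyl(methoxy)methyl arm of the (R)-catalyst blocks one face of the E-enamine, so butenone adds to the other face and fixes the isopropyl-bearing carbon as R (the (S)-catalyst gives the enantiomer).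

Step 2
Reactants: 4 (4R)-4-(propan-2-yl)cyclohex-2-en-1-one
Product: 5 (1R,5R,6R)-5-(propan-2-yl)-7-oxabicyclo[4.1.0]heptan-2-one
Conditions: 30% H2O2, NaOH (cat.), MeOH, 0 °C
Reagents that add atoms: hydrogen peroxide, OO
Why: Weitz–Scheffer nucleophilic epoxidation; hydroperoxide attacks the β-carbon axially anti to the neighbouring isopropyl group (through the half-chair with pseudoaxial isopropyl), so both C–O bonds end up trans to isopropyl, which is the configuration needed at C5 and C6.

Step 3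
Reactants: 5 (1R,5R,6R)-5-(propan-2-yl)-7-oxabicyclo[4.1.0]heptan-2-one
Product: 8 (1R,5S,6R)-5-(propan-2-yl)-7-oxabicyclo[4.1.0]hept-3-en-2-one, via lithium enolate 6 (not isolated), via sulfilimine adduct 7 (not isolated)
Conditions: LDA, THF, −78 °C; then PhS(Cl)=NtBu, −78 °C
Reagents that add atoms: none
Why: Mukaiyama dehydrogenation: the ketone can only enolise toward its CH2 side (the other α-carbon is an oxirane CH), the lithium enolate is sulfenylated by the sulfinimidoyl chloride and the adduct undergoes syn-elimination at low temperature to the enone, with no stereocentre touched.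

Step 4
Reactants: 8 (1R,5S,6R)-5-(propan-2-yl)-7-oxabicyclo[4.1.0]hept-3-en-2-one; 9 vinylmagnesium bromide; 10 3-bromo-2-methoxyprop-1-ene
Product: 12 (1R,3R,4S,5S,6R)-4-ethenyl-3-(2-methoxyprop-2-en-1-yl)-5-(propan-2-yl)-7-oxabicyclo[4.1.0]heptan-2-one, via magnesium enolate 11 (not isolated)
Conditions: 9 (1.3 equiv), CuBr·SMe2 (10 mol%), THF, −78 °C; then 10 (2 equiv), DMPU, −78 to 0 °C
Reagents that add atoms: vinylmagnesium bromide (9), C=C[Mg]Br; 3-bromo-2-methoxyprop-1-ene (10), COC(=C)CBr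
Why: Copper-catalysed conjugate addition followed by C-alkylation of the regiodefined enolate (vicinal difunctionalisation); vinyl enters anti to the adjacent isopropyl group and the allylic bromide then enters anti to the new vinyl group, giving the all-trans array that becomes the trans ring fusion (C7a and C3a).

Step 5
Reactants: 12 (1R,3R,4S,5S,6R)-4-ethenyl-3-(2-methoxyprop-2-en-1-yl)-5-(propan-2-yl)-7-oxabicyclo[4.1.0]heptan-2-one; 13 methyltriphenylphosphonium bromide
Product: 14 (1S,3R,4R,5S,6R)-4-ethenyl-3-(2-methoxyprop-2-en-1-yl)-2-methylidene-5-(propan-2-yl)-7-oxabicyclo[4.1.0]heptane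
Conditions: 13, KOtBu, THF, 0 °C; then 12, 0 °C to rt
Reagents that add atoms: methyltriphenylphosphonium bromide (13), C[P+](c1ccccc1)(c1ccccc1)c1ccccc1.[Br-]
Why: Wittig methylenation of the α,β-epoxy ketone gives the vinyl oxirane; the only epimerisable centre already carries its substituent in the favoured equatorial position, so no stereocentre changes.

Step 6
Reactants: 14 (1S,3R,4R,5S,6R)-4-ethenyl-3-(2-methoxyprop-2-en-1-yl)-2-methylidene-5-(propan-2-yl)-7-oxabicyclo[4.1.0]heptane
Product: 15 (3aR,5S,6R,7S,7aR)-5,6-epoxy-2-methoxy-4-methylidene-7-(propan-2-yl)-3a,4,5,6,7,7a-hexahydro-3H-indene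
Conditions: second-generation Grubbs catalyst (5 mol%), CH2Cl2, 40 °C
Reagents that add atoms: none
Why: Ring-closing metathesis of the vinyl group with the 1,1-disubstituted enol ether closes ring B as a trans-fused cyclopentene whose enol ether double bond is fixed at C1=C2; the exocyclic methylidene could only form four-membered rings and stays out.

Step 7
Reactants: 15 (3aR,5S,6R,7S,7aR)-5,6-epoxy-2-methoxy-4-methylidene-7-(propan-2-yl)-3a,4,5,6,7,7a-hexahydro-3H-indene; 16 (2E)-3-methylpent-2-enoic acid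
Product: 17 (3aR,5S,6R,7S,7aR)-6-hydroxy-2-methoxy-4-methylidene-7-(propan-2-yl)-3a,4,5,6,7,7a-hexahydro-3H-inden-5-yl (2E)-3-methylpent-2-enoate
Conditions: 16 (1.2 equiv), Pd2(dba)3·CHCl3 (2.5 mol%), PPh3 (10 mol%), Ph2BOH (10 mol%), THF, 0 °C
Reagents that add atoms: (2E)-3-methylpent-2-enoic acid (16), OC(=O)/C=C(\C)CC
Why: Proposed new method: zerovalent palladium ionises the vinyl oxirane with inversion to a π-allyl complex whose C6 alkoxide sits on the face opposite the metal; the alkoxide binds the acyloxyborinate Ph2B–O2CR (from Ph2BOH and the acid) and the resulting borate delivers its carboxylate intramolecularly to the near allyl terminus C5 anti to palladium (second inversion), so the C5–O bond forms with net retention, cis to the C6 hydroxyl and 1,2 instead of 1,4 (the exocyclic CH2 terminus is out of reach of the tether), after which protonolysis of the B–O bond by more acid turns the boron over; the closest known reaction types are the boron-co-catalysed retentive 1,2-addition of alcohols to vinyl epoxides under palladium catalysis and the palladium-catalysed 1,4-addition of carboxylic acids to diene monoepoxides.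

Step 8
Reactants: 17 (3aR,5S,6R,7S,7aR)-6-hydroxy-2-methoxy-4-methylidene-7-(propan-2-yl)-3a,4,5,6,7,7a-hexahydro-3H-inden-5-yl (2E)-3-methylpent-2-enoate; 18 (2S)-2-methylbutanoic acid
Product: 19 (3aR,5S,6R,7S,7aR)-2-methoxy-6-{[(2S)-2-methylbutanoyl]oxy}-4-methylidene-7-(propan-2-yl)-3a,4,5,6,7,7a-hexahydro-3H-inden-5-yl (2E)-3-methylpent-2-enoate
Conditions: 18 (1.5 equiv), DCC, DMAP (cat.), CH2Cl2, 0 °C to rt
Reagents that add atoms: (2S)-2-methylbutanoic acid (18), OC(=O)[C@@H](C)CC
Why: Steglich esterification of the equatorial C6 hydroxyl; no ring stereocentre is touched, the carbodiimide activation at low temperature avoids a ketene and so keeps the (S)-centre of the acid, and fast acylation outruns 1,2-acyl migration.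

Step 9
Reactants: 19 (3aR,5S,6R,7S,7aR)-2-methoxy-6-{[(2S)-2-methylbutanoyl]oxy}-4-methylidene-7-(propan-2-yl)-3a,4,5,6,7,7a-hexahydro-3H-inden-5-yl (2E)-3-methylpent-2-enoate; 20 1,1-diacetoxyethane
Product: 22 (1S,3aR,5S,6R,7S,7aR)-1-[(1R)-1-acetoxyethyl]-6-{[(2S)-2-methylbutanoyl]oxy}-4-methylidene-2-oxo-7-(propan-2-yl)octahydro-1H-inden-5-yl (2E)-3-methylpent-2-enoate (CNP0124625.1), via mixed ketal 21 (not isolated)
Conditions: 20 (1.5 equiv), TMSOTf (10 mol%), CH2Cl2, −78 °C; then pH 7 aqueous work-up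
Reagents that add atoms: 1,1-diacetoxyethane (20), CC(OC(C)=O)OC(C)=O; water, O
Why: Mukaiyama–Isler-type addition of the regiodefined enol ether to the acyloxycarbenium ion released from the acylal; C1 is attacked on the face away from the C7a–C7 bond (side chain trans, also the thermodynamic epimer), the open antiperiplanar transition state known from acetal aldol additions gives the syn (1S,1'R) pair, and hydrolysis of the mixed ketal on work-up reveals the C2 ketone.

**Compound list**
1 | 3-methylbutanal | CC(C)CC=O | starting material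
2 | but-3-en-2-one | CC(=O)C=C | starting material
3 | (2R)-5-oxo-2-(propan-2-yl)hexanal (keto aldehyde) | O=C[C@@H](C(C)C)CCC(C)=O | intermediate
4 | (4R)-4-(propan-2-yl)cyclohex-2-en-1-one ((R)-cryptone) | O=C1C=C[C@@H](C(C)C)CC1 | intermediate
5 | (1R,5R,6R)-5-(propan-2-yl)-7-oxabicyclo[4.1.0]heptan-2-one (epoxide oxygen trans to isopropyl) | O=C1CC[C@H](C(C)C)[C@H]2O[C@@H]12 | intermediate
6 | lithium enolate of 5 (C2=C3 enolate) | [Li]OC1=CC[C@H](C(C)C)[C@H]2O[C@@H]12 | intermediate
7 | sulfilimine adduct of 5 at C3 (S-phenyl-N-tert-butyl; mixture at C3 and sulfur) | O=C1C(S(=NC(C)(C)C)c3ccccc3)C[C@H](C(C)C)[C@H]2O[C@@H]12 | intermediate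
8 | (1R,5S,6R)-5-(propan-2-yl)-7-oxabicyclo[4.1.0]hept-3-en-2-one | O=C1C=C[C@H](C(C)C)[C@H]2O[C@@H]12 | intermediate
9 | vinylmagnesium bromide | C=C[Mg]Br | starting material
10 | 3-bromo-2-methoxyprop-1-ene | COC(=C)CBr | starting material
11 | magnesium enolate after vinyl addition (vinyl trans to isopropyl) | Br[Mg]OC1=C[C@@H](C=C)[C@H](C(C)C)[C@H]2O[C@@H]12 | intermediate
12 | (1R,3R,4S,5S,6R)-4-ethenyl-3-(2-methoxyprop-2-en-1-yl)-5-(propan-2-yl)-7-oxabicyclo[4.1.0]heptan-2-one | O=C1[C@H](CC(OC)=C)[C@@H](C=C)[C@H](C(C)C)[C@H]2O[C@@H]12 | intermediate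
13 | methyltriphenylphosphonium bromide | C[P+](c1ccccc1)(c1ccccc1)c1ccccc1.[Br-] | starting material
14 | (1S,3R,4R,5S,6R)-4-ethenyl-3-(2-methoxyprop-2-en-1-yl)-2-methylidene-5-(propan-2-yl)-7-oxabicyclo[4.1.0]heptane | C=C1[C@H](CC(OC)=C)[C@@H](C=C)[C@H](C(C)C)[C@H]2O[C@@H]12 | intermediate
15 | (3aR,5S,6R,7S,7aR)-5,6-epoxy-2-methoxy-4-methylidene-7-(propan-2-yl)-3a,4,5,6,7,7a-hexahydro-3H-indene (trans-fused, C1=C2 enol ether) | C=C1[C@@H]2CC(OC)=C[C@H]2[C@H](C(C)C)[C@H]3O[C@@H]13 | intermediate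
16 | (2E)-3-methylpent-2-enoic acid | OC(=O)/C=C(\C)CC | starting material
17 | (3aR,5S,6R,7S,7aR)-6-hydroxy-2-methoxy-4-methylidene-7-(propan-2-yl)-3a,4,5,6,7,7a-hexahydro-3H-inden-5-yl (2E)-3-methylpent-2-enoate | C=C1[C@@H]2CC(OC)=C[C@H]2[C@H](C(C)C)[C@@H](O)[C@H]1OC(=O)/C=C(\C)CC | intermediate
18 | (2S)-2-methylbutanoic acid | OC(=O)[C@@H](C)CC | starting material
19 | (3aR,5S,6R,7S,7aR)-2-methoxy-6-{[(2S)-2-methylbutanoyl]oxy}-4-methylidene-7-(propan-2-yl)-3a,4,5,6,7,7a-hexahydro-3H-inden-5-yl (2E)-3-methylpent-2-enoate | C=C1[C@@H]2CC(OC)=C[C@H]2[C@H](C(C)C)[C@@H](OC(=O)[C@@H](C)CC)[C@H]1OC(=O)/C=C(\C)CC | intermediate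
20 | 1,1-diacetoxyethane | CC(OC(C)=O)OC(C)=O | starting material
21 | mixed methyl acetyl ketal of 22 at C2 (mixture at C2) | C=C1[C@@H]2CC(OC)(OC(C)=O)[C@H]([C@@H](C)OC(C)=O)[C@H]2[C@H](C(C)C)[C@@H](OC(=O)[C@@H](C)CC)[C@H]1OC(=O)/C=C(\C)CC | intermediate
22 | (1S,3aR,5S,6R,7S,7aR)-1-[(1R)-1-acetoxyethyl]-6-{[(2S)-2-methylbutanoyl]oxy}-4-methylidene-2-oxo-7-(propan-2-yl)octahydro-1H-inden-5-yl (2E)-3-methylpent-2-enoate (CNP0124625.1) | C=C1[C@@H]2CC(=O)[C@H]([C@@H](C)OC(C)=O)[C@H]2[C@H](C(C)C)[C@@H](OC(=O)[C@@H](C)CC)[C@H]1OC(=O)/C=C(\C)CC | target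

**Totals**
Total step count: 9. Longest linear sequence: 9.

**Three steps most likely to fail**

Step 7 (the proposed new step). The risks are attack of the carboxylate at the exocyclic CH2 terminus (1,4-product), re-ionisation of the allylic ester product by the catalyst, and protonation of the enol ether by the acid. The fallback uses known chemistry and sets out from 15. Pd(PPh3)4 (cat.) under CO2 (1 atm) in THF inserts CO2 into the vinyl oxirane with retention and gives (3aR,5S,6R,7S,7aR)-2-methoxy-4-methylidene-7-(propan-2-yl)-3a,4,5,6,7,7a-hexahydro-3H-indene-5,6-diyl carbonate F2, in which the five-membered carbonate enforces the cis-1,2 outcome. K2CO3 in MeOH frees (3aR,5S,6R,7S,7aR)-2-methoxy-4-methylidene-7-(propan-2-yl)-3a,4,5,6,7,7a-hexahydro-3H-indene-5,6-diol F3. Borinic-acid-catalysed acylation (Ph2BOCH2CH2NH2 10 mol%, (2S)-2-methylbutanoic anhydride, iPr2NEt, MeCN) selects the equatorial C6 hydroxyl of the cis-diol and gives (3aR,5S,6R,7S,7aR)-5-hydroxy-2-methoxy-4-methylidene-7-(propan-2-yl)-3a,4,5,6,7,7a-hexahydro-3H-inden-6-yl (2S)-2-methylbutanoate F4. Esterification of the axial allylic C5 hydroxyl with acid 16 (DCC, DMAP) then returns to the route at 19.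

Step 9. The risks are a low syn/anti ratio at the carbinol carbon and ionisation of the C5 allylic ester by the Lewis acid. The fallback sets out from 19. NBS in THF/H2O (NaHCO3, 0 °C) brominates the enol ether at C1 only and gives (1R,3aR,5S,6R,7S,7aR)-1-bromo-6-{[(2S)-2-methylbutanoyl]oxy}-4-methylidene-2-oxo-7-(propan-2-yl)octahydro-1H-inden-5-yl (2E)-3-methylpent-2-enoate F5. SmI2 (2.2 equiv) with acetaldehyde in THF at −78 °C forms the samarium enolate at C1 regiospecifically, and its closed chair transition state gives the anti aldol (1S,3aR,5S,6R,7S,7aR)-1-[(1S)-1-hydroxyethyl]-6-{[(2S)-2-methylbutanoyl]oxy}-4-methylidene-2-oxo-7-(propan-2-yl)octahydro-1H-inden-5-yl (2E)-3-methylpent-2-enoate F6. A Mitsunobu reaction with acetic acid (PPh3, DIAD) inverts the carbinol centre and installs the acetate, which comes back to the route at 22.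

Step 4. The risks are attack of the Grignard or copper reagent on the oxirane or the carbonyl, base-induced aromatisation of the epoxy enone 8, and sluggish alkylation of the magnesium enolate. The fallback sets out from 8 and separates the two bond formations. A Hayashi–Miyaura-type addition of potassium vinyltrifluoroborate with [Rh(OH)(cod)]2 (3 mol%) in dioxane/H2O at 40 °C adds vinyl anti to isopropyl under nearly neutral conditions and gives (1R,4S,5S,6R)-4-ethenyl-5-(propan-2-yl)-7-oxabicyclo[4.1.0]heptan-2-one F1. LDA (THF, −78 °C) can only enolise the CH2 side; alkylation with 10 in the presence of DMPU occurs trans to vinyl and returns to the route at 12.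

**Further compounds**
F1 | step 4 | (1R,4S,5S,6R)-4-ethenyl-5-(propan-2-yl)-7-oxabicyclo[4.1.0]heptan-2-one | O=C1C[C@@H](C=C)[C@H](C(C)C)[C@H]2O[C@@H]12
F2 | step 7 | (3aR,5S,6R,7S,7aR)-2-methoxy-4-methylidene-7-(propan-2-yl)-3a,4,5,6,7,7a-hexahydro-3H-indene-5,6-diyl carbonate | C=C1[C@@H]2CC(OC)=C[C@H]2[C@H](C(C)C)[C@H]3OC(=O)O[C@@H]13
F3 | step 7 | (3aR,5S,6R,7S,7aR)-2-methoxy-4-methylidene-7-(propan-2-yl)-3a,4,5,6,7,7a-hexahydro-3H-indene-5,6-diol | C=C1[C@@H]2CC(OC)=C[C@H]2[C@H](C(C)C)[C@@H](O)[C@H]1O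
F4 | step 7 | (3aR,5S,6R,7S,7aR)-5-hydroxy-2-methoxy-4-methylidene-7-(propan-2-yl)-3a,4,5,6,7,7a-hexahydro-3H-inden-6-yl (2S)-2-methylbutanoate | C=C1[C@@H]2CC(OC)=C[C@H]2[C@H](C(C)C)[C@@H](OC(=O)[C@@H](C)CC)[C@H]1O
F5 | step 9 | (1R,3aR,5S,6R,7S,7aR)-1-bromo-6-{[(2S)-2-methylbutanoyl]oxy}-4-methylidene-2-oxo-7-(propan-2-yl)octahydro-1H-inden-5-yl (2E)-3-methylpent-2-enoate | C=C1[C@@H]2CC(=O)[C@H](Br)[C@H]2[C@H](C(C)C)[C@@H](OC(=O)[C@@H](C)CC)[C@H]1OC(=O)/C=C(\C)CC
F6 | step 9 | (1S,3aR,5S,6R,7S,7aR)-1-[(1S)-1-hydroxyethyl]-6-{[(2S)-2-methylbutanoyl]oxy}-4-methylidene-2-oxo-7-(propan-2-yl)octahydro-1H-inden-5-yl (2E)-3-methylpent-2-enoate | C=C1[C@@H]2CC(=O)[C@H]([C@H](C)O)[C@H]2[C@H](C(C)C)[C@@H](OC(=O)[C@@H](C)CC)[C@H]1OC(=O)/C=C(\C)CC
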